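Ring C of the flavanonol is disconnected at C2–C3. Its precursor is a seven-membered 1,3-benzodioxepin-5-one: the cyclic acetal that ties the ring A phenol oxygen (O1) and the α-ketol oxygen (the later 3-OH) to the ring B aldehyde carbon (C2), used as a mixture of acetal epimers. A chiral Brønsted acid ionises the acetal and lets the enediol carbon C3 re-attack C2, a stereoconvergent oxygen-to-carbon ring contraction that closes ring C and sets C2 and C3 in one operation. It exploits the O1–C2(aryl)–C3(OH)–C4(=O) array, whose electron-rich 2,4-dioxygenated ring B stabilises a cation at C2. The side-chain stereocentre comes from an Evans alkylation.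

Key step: step 15

Remark: ring C atoms are numbered as in the flavanone product in all compounds (O1, C2, C3 carrying O3, C4), and the O-silylated glycolic Weinreb amide used in step 9 is taken to be a commercial reagent.

Step 1
Reactants: 1 (S)-4-benzyl-1,3-oxazolidin-2-one; 2 3-methylbut-2-enoyl chloride
Product: 4 (S)-4-benzyl-3-(3-methylbut-2-enoyl)-1,3-oxazolidin-2-one, via N-lithio oxazolidinone 3 (not isolated)
Conditions: n-BuLi, THF, −78 °C; then 2, −78 → 0 °C
Reagents that add atoms: none
Why: N-acylation of the lithiated oxazolidinone with the acid chloride is the standard way to attach the Evans auxiliary and creates no stereocentre.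

Step 2
Reactants: 4 (S)-4-benzyl-3-(3-methylbut-2-enoyl)-1,3-oxazolidin-2-one; 5 1-bromo-3-methylbut-2-ene (prenyl bromide)
Product: 7 (S)-4-benzyl-3-[(2S)-5-methyl-2-(prop-1-en-2-yl)hex-4-enoyl]-1,3-oxazolidin-2-one, via sodium dienolate 6 (not isolated)
Conditions: NaN(SiMe3)2, THF, −78 °C; then 5, −78 → −20 °C
Reagents that add atoms: none
Why: Evans asymmetric alkylation in its deconjugative form, in which the chelated Z-dienolate is alkylated at the α-carbon on the face opposite the benzyl group of the auxiliary, should set the S stereocentre (the later side-chain centre) and move the double bond out of conjugation to give the isopropenyl group.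

Step 3
Reactants: 7 (S)-4-benzyl-3-[(2S)-5-methyl-2-(prop-1-en-2-yl)hex-4-enoyl]-1,3-oxazolidin-2-one
Product: 8 (S)-4-benzyl-3-[(2S)-3-(3,3-dimethyloxiran-2-yl)-2-(prop-1-en-2-yl)propanoyl]-1,3-oxazolidin-2-one (both epoxide epimers)
Conditions: mCPBA, NaHCO3, CH2Cl2, 0 °C
Reagents that add atoms: 3-chloroperoxybenzoic acid (mCPBA), OOC(=O)c1cccc(Cl)c1
Why: Prilezhaev epoxidation selects the electron-rich trisubstituted alkene over the 1,1-disubstituted isopropenyl group, and the new epoxide stereocentre (formed unselectively) is erased when the next step turns that carbon into CH2.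

Step 4
Reactants: 8 (S)-4-benzyl-3-[(2S)-3-(3,3-dimethyloxiran-2-yl)-2-(prop-1-en-2-yl)propanoyl]-1,3-oxazolidin-2-one
Product: 9 (2S)-5-methyl-2-(prop-1-en-2-yl)hexane-1,5-diol
Conditions: LiAlH4, THF, 0 → 40 °C
Reagents that add atoms: none
Why: Hydride reduction cleaves the imide to the primary alcohol with release of the auxiliary and opens the trisubstituted epoxide at its less substituted carbon to the tertiary alcohol, without touching the stereocentre.

Step 5
Reactants: 9 (2S)-5-methyl-2-(prop-1-en-2-yl)hexane-1,5-diol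
Product: 10 (5S)-6-iodo-2-methyl-5-(prop-1-en-2-yl)hexan-2-ol
Conditions: PPh3, I2, imidazole (premixed), CH2Cl2, 0 °C
Reagents that add atoms: iodine, [I][I]
Why: Appel-type iodination converts only the primary alcohol, because the tertiary alcohol cannot undergo the SN2 displacement of the oxyphosphonium group.

Step 6
Reactants: 10 (5S)-6-iodo-2-methyl-5-(prop-1-en-2-yl)hexan-2-ol
Product: 11 triethyl{[(5S)-6-iodo-2-methyl-5-(prop-1-en-2-yl)hexan-2-yl]oxy}silane
Conditions: TESOTf, 2,6-lutidine, CH2Cl2, −78 °C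
Reagents that add atoms: triethylsilyl trifluoromethanesulfonate (TESOTf), CC[Si](CC)(CC)OS(=O)(=O)C(F)(F)F
Why: Silyl ether protection of the tertiary alcohol with the silyl triflate prevents alkoxide-driven tetrahydropyran formation and quenching of the aryllithium in the coupling step.

Step 7
Reactants: 12 5-methoxybenzene-1,3-diol (5-methoxyresorcinol)
Product: 13 1-methoxy-3,5-bis(methoxymethoxy)benzene
Conditions: MOMCl, i-Pr2NEt, CH2Cl2, 0 → 25 °C
Reagents that add atoms: chloromethyl methyl ether (MOMCl), COCCl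
Why: Williamson-type O-alkylation of both phenols installs the two methoxymethyl ethers that direct the two ortho-metalations.

Step 8
Reactants: 13 1-methoxy-3,5-bis(methoxymethoxy)benzene; 11 triethyl{[(5S)-6-iodo-2-methyl-5-(prop-1-en-2-yl)hexan-2-yl]oxy}silane
Product: 15 triethyl({(5R)-6-[4-methoxy-2,6-bis(methoxymethoxy)phenyl]-2-methyl-5-(prop-1-en-2-yl)hexan-2-yl}oxy)silane, via aryllithium 14 (not isolated)
Conditions: n-BuLi, THF, 0 °C; then 11, 0 → 25 °C
Reagents that add atoms: none
Why: Directed ortho-metalation should take place at the position flanked by both methoxymethoxy groups, and SN2 alkylation of the aryllithium by the primary iodide forms the aryl–CH2 bond without touching the β-stereocentre, whose descriptor changes from S to R only through the priority rules.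

Step 9
Reactants: 15 triethyl({(5R)-6-[4-methoxy-2,6-bis(methoxymethoxy)phenyl]-2-methyl-5-(prop-1-en-2-yl)hexan-2-yl}oxy)silane; 16 2-[(tert-butyldimethylsilyl)oxy]-N-methoxy-N-methylacetamide
Product: 18 2-[(tert-butyldimethylsilyl)oxy]-1-{6-methoxy-2,4-bis(methoxymethoxy)-3-[(2R)-5-methyl-2-(prop-1-en-2-yl)-5-[(triethylsilyl)oxy]hexyl]phenyl}ethan-1-one, via lithiated arene 17 (not isolated)
Conditions: n-BuLi, THF, 0 °C; then 16, −78 → 0 °C; aq. NH4Cl
Reagents that add atoms: none
Why: A second directed ortho-metalation at one of the two equivalent remaining ring positions (between OMe and OMOM) followed by Weinreb ketone synthesis installs the protected hydroxyacetyl group that carries C4 and C3 of ring C.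

Step 10
Reactants: 18 2-[(tert-butyldimethylsilyl)oxy]-1-{6-methoxy-2,4-bis(methoxymethoxy)-3-[(2R)-5-methyl-2-(prop-1-en-2-yl)-5-[(triethylsilyl)oxy]hexyl]phenyl}ethan-1-one
Product: 19 1-{2,4-dihydroxy-3-[(2R)-5-hydroxy-5-methyl-2-(prop-1-en-2-yl)hexyl]-6-methoxyphenyl}-2-hydroxyethan-1-one
Conditions: HCl (0.5 M in MeOH), 40 °C
Reagents that add atoms: none
Why: Acid-catalysed solvolysis of the two aryl MOM acetals and the two alkyl silyl ethers in one operation should give the phenol/α-ketol pair needed for the cyclic acetal.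

Step 11
Reactants: 20 2,4-dihydroxybenzaldehyde
Product: 21 2,4-bis[(tert-butyldimethylsilyl)oxy]benzaldehyde
Conditions: TBSCl, imidazole, DMF, 25 °C
Reagents that add atoms: tert-butyldimethylsilyl chloride (TBSCl), CC(C)(C)[Si](C)(C)Cl
Why: Standard silyl ether protection of both phenols masks ring B as acid-tolerant, still electron-donating silyl ethers that fluoride removes at the end.

Step 12
Reactants: 21 2,4-bis[(tert-butyldimethylsilyl)oxy]benzaldehyde
Product: 22 1-(dimethoxymethyl)-2,4-bis[(tert-butyldimethylsilyl)oxy]benzene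
Conditions: HC(OMe)3 (neat), PPTS (cat.), 25 °C
Reagents that add atoms: trimethyl orthoformate, COC(OC)OC
Why: Acid-catalysed acetalisation with the orthoformate activates the electron-rich aldehyde as its dimethyl acetal for the transacetalisation.

Step 13
Reactants: 19 1-{2,4-dihydroxy-3-[(2R)-5-hydroxy-5-methyl-2-(prop-1-en-2-yl)hexyl]-6-methoxyphenyl}-2-hydroxyethan-1-one; 22 1-(dimethoxymethyl)-2,4-bis[(tert-butyldimethylsilyl)oxy]benzene
Product: 23 2-{2,4-bis[(tert-butyldimethylsilyl)oxy]phenyl}-8-hydroxy-9-[(2R)-5-hydroxy-5-methyl-2-(prop-1-en-2-yl)hexyl]-6-methoxy-2H-1,3-benzodioxepin-5(4H)-one (both epimers at the acetal carbon)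
Conditions: PPTS (10 mol %), 5 Å molecular sieves, CH2Cl2, 25 °C
Reagents that add atoms: none
Why: Acid-catalysed transacetalisation by the phenol ortho to the ketone (the later O1) and the primary ketol hydroxyl (the later O3), the only pair of hydroxyls that can share a ring, should close the seven-membered mixed acetal, driven by uptake of methanol on the sieves, and the new acetal centre forms as a mixture of epimers that is used as such.

Step 14
Reactants: 23 2-{2,4-bis[(tert-butyldimethylsilyl)oxy]phenyl}-8-hydroxy-9-[(2R)-5-hydroxy-5-methyl-2-(prop-1-en-2-yl)hexyl]-6-methoxy-2H-1,3-benzodioxepin-5(4H)-one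
Product: 24 8-[(tert-butyldimethylsilyl)oxy]-2-{2,4-bis[(tert-butyldimethylsilyl)oxy]phenyl}-9-[(2R)-5-hydroxy-5-methyl-2-(prop-1-en-2-yl)hexyl]-6-methoxy-2H-1,3-benzodioxepin-5(4H)-one (both epimers at the acetal carbon)
Conditions: TBSCl, imidazole, DMF, 0 → 25 °C
Reagents that add atoms: tert-butyldimethylsilyl chloride (TBSCl), CC(C)(C)[Si](C)(C)Cl
Why: Silyl ether protection of the remaining phenol, which the tertiary alcohol does not undergo under these conditions, lowers the nucleophilicity of ring A at O7 and C6 before the acid-mediated key step.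

Step 15
Reactants: 24 8-[(tert-butyldimethylsilyl)oxy]-2-{2,4-bis[(tert-butyldimethylsilyl)oxy]phenyl}-9-[(2R)-5-hydroxy-5-methyl-2-(prop-1-en-2-yl)hexyl]-6-methoxy-2H-1,3-benzodioxepin-5(4H)-one
Product: 25 (2R,3R)-7-[(tert-butyldimethylsilyl)oxy]-2-{2,4-bis[(tert-butyldimethylsilyl)oxy]phenyl}-3-hydroxy-8-[(2R)-5-hydroxy-5-methyl-2-(prop-1-en-2-yl)hexyl]-5-methoxy-2,3-dihydro-4H-chromen-4-one
Conditions: 3,3'-bis(2,4,6-triisopropylphenyl)-1,1'-binaphthyl-2,2'-diyl N-triflylphosphoramide (10 mol %, one antipode, chosen for the 3R product), 5 Å molecular sieves, toluene (0.01 M), 40 °C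
Reagents that add atoms: none
Why: Proposed new method: the chiral acid protonates the ketone/O3 site of either acetal epimer of 24, the C2–O3 bond ionises to one and the same aryl(aryloxy)carbenium ion stabilised by the 2,4-disiloxyphenyl ring, the released α-ketol enolises to an enediol held by hydrogen bonds to the chiral phosphoramide anion, and its C3 carbon attacks C2, so that the seven-membered acetal contracts to ring C by a formal 1,2 shift of C2 from oxygen to carbon, the 3-OH and the C4 ketone being already in place. The closest known reaction type is the chiral phosphoric acid-catalysed Petasis–Ferrier-type ring contraction of seven-membered cyclic vinyl acetals, which runs through the same oxocarbenium/enol ion pair, together with Mukaiyama-type additions of enol derivatives to acetals. Ring C closes in a 6-(enolendo)-endo-trig mode. C3 is set by the chiral anion, which covers one face of the bound enediol (catalyst control; the antipode that gives 3R would be fixed on a model acetal), and C2 follows C3, because the half-chair transition state and the product carry the aryl group and the 3-OH trans and pseudo-equatorial and any cis isomer can be corrected through reversible ionisation of the O1–C2 bond. The step needs attack by C3 instead of C4 of the enediol, secured because C4 attack would be a 5-endo-trig closure to a quaternary centre giving an aldehyde instead of the aryl-conjugated ketone, and it needs the unproductive cleavage of the C2–O1 bond to stay reversible and free of intermolecular arylation, which the O7 silyl ether and high dilution support.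

Step 16
Reactants: 25 (2R,3R)-7-[(tert-butyldimethylsilyl)oxy]-2-{2,4-bis[(tert-butyldimethylsilyl)oxy]phenyl}-3-hydroxy-8-[(2R)-5-hydroxy-5-methyl-2-(prop-1-en-2-yl)hexyl]-5-methoxy-2,3-dihydro-4H-chromen-4-one
Product: 26 (2R,3R)-2-(2,4-dihydroxyphenyl)-3,7-dihydroxy-8-[(2R)-5-hydroxy-5-methyl-2-(prop-1-en-2-yl)hexyl]-5-methoxy-2,3-dihydro-4H-chromen-4-one (CID44584091)
Conditions: HF·pyridine, pyridine, THF, 0 → 25 °C
Reagents that add atoms: none
Why: Fluoride-mediated silyl ether cleavage under buffered, non-basic conditions should free the three phenols without opening ring C, dehydrating the tertiary alcohol or disturbing the trans-configured C2 and C3.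

Compound list

1 | (S)-4-benzyl-1,3-oxazolidin-2-one | O=C1N[C@@H](Cc2ccccc2)CO1 | starting material
2 | 3-methylbut-2-enoyl chloride | CC(C)=CC(=O)Cl | starting material
3 | lithium salt of (S)-4-benzyl-1,3-oxazolidin-2-one (N-lithio oxazolidinone) | O=C1[N-][C@@H](Cc2ccccc2)CO1.[Li+] | intermediate
4 | (S)-4-benzyl-3-(3-methylbut-2-enoyl)-1,3-oxazolidin-2-one | CC(C)=CC(=O)N1[C@@H](Cc2ccccc2)COC1=O | intermediate
5 | 1-bromo-3-methylbut-2-ene (prenyl bromide) | CC(C)=CCBr | starting material
6 | sodium Z-dienolate of 4 | C=C(C)/C=C(\[O-])N1[C@@H](Cc2ccccc2)COC1=O.[Na+] | intermediate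
7 | (S)-4-benzyl-3-[(2S)-5-methyl-2-(prop-1-en-2-yl)hex-4-enoyl]-1,3-oxazolidin-2-one | C=C(C)[C@H](CC=C(C)C)C(=O)N1[C@@H](Cc2ccccc2)COC1=O | intermediate
8 | (S)-4-benzyl-3-[(2S)-3-(3,3-dimethyloxiran-2-yl)-2-(prop-1-en-2-yl)propanoyl]-1,3-oxazolidin-2-one, both epoxide epimers | C=C(C)[C@H](CC1OC1(C)C)C(=O)N1[C@@H](Cc2ccccc2)COC1=O | intermediate
9 | (2S)-5-methyl-2-(prop-1-en-2-yl)hexane-1,5-diol | C=C(C)[C@H](CCC(C)(C)O)CO | intermediate
10 | (5S)-6-iodo-2-methyl-5-(prop-1-en-2-yl)hexan-2-ol | C=C(C)[C@H](CCC(C)(C)O)CI | intermediate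
11 | triethyl{[(5S)-6-iodo-2-methyl-5-(prop-1-en-2-yl)hexan-2-yl]oxy}silane | C=C(C)[C@H](CCC(C)(C)O[Si](CC)(CC)CC)CI | intermediate
12 | 5-methoxybenzene-1,3-diol (5-methoxyresorcinol) | COc1cc(O)cc(O)c1 | starting material
13 | 1-methoxy-3,5-bis(methoxymethoxy)benzene | COCOc1cc(OC)cc(OCOC)c1 | intermediate
14 | [4-methoxy-2,6-bis(methoxymethoxy)phenyl]lithium | [Li]c1c(OCOC)cc(OC)cc1OCOC | intermediate
15 | triethyl({(5R)-6-[4-methoxy-2,6-bis(methoxymethoxy)phenyl]-2-methyl-5-(prop-1-en-2-yl)hexan-2-yl}oxy)silane | C=C(C)[C@H](CCC(C)(C)O[Si](CC)(CC)CC)Cc1c(OCOC)cc(OC)cc1OCOC | intermediate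
16 | 2-[(tert-butyldimethylsilyl)oxy]-N-methoxy-N-methylacetamide | CON(C)C(=O)CO[Si](C)(C)C(C)(C)C | starting material
17 | aryllithium from 15, lithiated between the OMe and OMOM groups | C=C(C)[C@H](CCC(C)(C)O[Si](CC)(CC)CC)Cc1c(OCOC)cc(OC)c([Li])c1OCOC | intermediate
18 | 2-[(tert-butyldimethylsilyl)oxy]-1-{6-methoxy-2,4-bis(methoxymethoxy)-3-[(2R)-5-methyl-2-(prop-1-en-2-yl)-5-[(triethylsilyl)oxy]hexyl]phenyl}ethan-1-one | C=C(C)[C@H](CCC(C)(C)O[Si](CC)(CC)CC)Cc1c(OCOC)cc(OC)c(C(=O)CO[Si](C)(C)C(C)(C)C)c1OCOC | intermediate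
19 | 1-{2,4-dihydroxy-3-[(2R)-5-hydroxy-5-methyl-2-(prop-1-en-2-yl)hexyl]-6-methoxyphenyl}-2-hydroxyethan-1-one | C=C(C)[C@H](CCC(C)(C)O)Cc1c(O)cc(OC)c(C(=O)CO)c1O | intermediate
20 | 2,4-dihydroxybenzaldehyde | O=Cc1ccc(O)cc1O | starting material
21 | 2,4-bis[(tert-butyldimethylsilyl)oxy]benzaldehyde | O=Cc1ccc(O[Si](C)(C)C(C)(C)C)cc1O[Si](C)(C)C(C)(C)C | intermediate
22 | 1-(dimethoxymethyl)-2,4-bis[(tert-butyldimethylsilyl)oxy]benzene | COC(OC)c1ccc(O[Si](C)(C)C(C)(C)C)cc1O[Si](C)(C)C(C)(C)C | intermediate
23 | 2-{2,4-bis[(tert-butyldimethylsilyl)oxy]phenyl}-8-hydroxy-9-[(2R)-5-hydroxy-5-methyl-2-(prop-1-en-2-yl)hexyl]-6-methoxy-2H-1,3-benzodioxepin-5(4H)-one, both epimers at the acetal carbon | C=C(C)[C@H](CCC(C)(C)O)Cc1c(O)cc(OC)c2C(=O)COC(c3ccc(O[Si](C)(C)C(C)(C)C)cc3O[Si](C)(C)C(C)(C)C)Oc12 | intermediate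
24 | 8-[(tert-butyldimethylsilyl)oxy]-2-{2,4-bis[(tert-butyldimethylsilyl)oxy]phenyl}-9-[(2R)-5-hydroxy-5-methyl-2-(prop-1-en-2-yl)hexyl]-6-methoxy-2H-1,3-benzodioxepin-5(4H)-one, both epimers at the acetal carbon | C=C(C)[C@H](CCC(C)(C)O)Cc1c(O[Si](C)(C)C(C)(C)C)cc(OC)c2C(=O)COC(c3ccc(O[Si](C)(C)C(C)(C)C)cc3O[Si](C)(C)C(C)(C)C)Oc12 | intermediate
25 | (2R,3R)-7-[(tert-butyldimethylsilyl)oxy]-2-{2,4-bis[(tert-butyldimethylsilyl)oxy]phenyl}-3-hydroxy-8-[(2R)-5-hydroxy-5-methyl-2-(prop-1-en-2-yl)hexyl]-5-methoxy-2,3-dihydro-4H-chromen-4-one | C=C(C)[C@H](CCC(C)(C)O)Cc1c(O[Si](C)(C)C(C)(C)C)cc(OC)c2c1O[C@H](c1ccc(O[Si](C)(C)C(C)(C)C)cc1O[Si](C)(C)C(C)(C)C)[C@@H](O)C2=O | intermediate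
26 | (2R,3R)-2-(2,4-dihydroxyphenyl)-3,7-dihydroxy-8-[(2R)-5-hydroxy-5-methyl-2-(prop-1-en-2-yl)hexyl]-5-methoxy-2,3-dihydro-4H-chromen-4-one (CID44584091) | C=C(C)[C@H](CCC(C)(C)O)Cc1c(O)cc(OC)c2c1O[C@H](c1ccc(O)cc1O)[C@@H](O)C2=O | target

Total step count: 16 steps.

Longest linear sequence: 13 steps (steps 1–6, 8, 9, 10, 13, 14, 15, 16).

The three steps most likely to fail

1. Step 15 (Proposed new method). Ionisation may run mainly through the unproductive C2–O1 cleavage and drain into intermolecular arylation or hydrolysis. The ketol may also enolise too slowly, or the chiral anion may discriminate the enediol faces poorly, so that both ring diastereomers form. The fallback uses known chemistry and replaces catalyst control by separation; it sets out from 24. Soft enolisation with TiCl4 and i-Pr2NEt in CH2Cl2 at −78 °C should give the chlorotitanium enolate chelated through O3, while the same Lewis acid ionises the chelated C2–O3 bond. An intramolecular titanium-enolate addition to the acetal (a Mukaiyama-type aldol to an acetal) then closes ring C at C2–C3 to the trans ketol, as a mixture of 25 and the (2S,3S) ring diastereomer of 25 F1. Because the side-chain centre is fixed, the two are diastereomers and would be separated by preparative HPLC on a chiral stationary phase. The route is rejoined at 25.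

2. Step 8. The hindered aryllithium may act as a base on the β-branched iodide, eliminating to the conjugated diene, or may substitute too slowly. The fallback sets out from 13 and 11. Aryllithium 14 is quenched with 1,2-dibromotetrachloroethane to give 2-bromo-5-methoxy-1,3-bis(methoxymethoxy)benzene F2. Iodide 11 is converted with Zn dust and LiCl in THF into {(2S)-5-methyl-2-(prop-1-en-2-yl)-5-[(triethylsilyl)oxy]hexyl}zinc iodide F3. Negishi coupling of F2 with F3 (Pd(OAc)2, SPhos, THF, 50 °C) should give 15, where the route is rejoined.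

3. Step 13. The chelated, flanked phenol may close the seven-membered ring too slowly, so that acyclic mixed acetals and oligomers accumulate, or the acid may start the ring contraction without stereocontrol. The fallback sets out from 19 and aldehyde 21. TMSCl and Et3N in CH2Cl2 at 0 °C silylate the two phenols and the primary hydroxyl to the tris(trimethylsilyl) ether of 19 F4. Noyori acetalisation of F4 with 21 and catalytic TMSOTf in CH2Cl2 at −78 °C, under kinetic control and driven by loss of hexamethyldisiloxane, should give the 8-O-trimethylsilyl ether of 23 F5. Aqueous NaHCO3 work-up and chromatography remove the aryl trimethylsilyl group and return 23.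

Further compounds

F1 | step 15 | (2S,3S)-7-[(tert-butyldimethylsilyl)oxy]-2-{2,4-bis[(tert-butyldimethylsilyl)oxy]phenyl}-3-hydroxy-8-[(2R)-5-hydroxy-5-methyl-2-(prop-1-en-2-yl)hexyl]-5-methoxy-2,3-dihydro-4H-chromen-4-one | C=C(C)[C@H](CCC(C)(C)O)Cc1c(O[Si](C)(C)C(C)(C)C)cc(OC)c2c1O[C@@H](c1ccc(O[Si](C)(C)C(C)(C)C)cc1O[Si](C)(C)C(C)(C)C)[C@H](O)C2=O
F2 | step 8 | 2-bromo-5-methoxy-1,3-bis(methoxymethoxy)benzene | Brc1c(OCOC)cc(OC)cc1OCOC
F3 | step 8 | {(2S)-5-methyl-2-(prop-1-en-2-yl)-5-[(triethylsilyl)oxy]hexyl}zinc iodide | C=C(C)[C@H](CCC(C)(C)O[Si](CC)(CC)CC)C[Zn]I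
F4 | step 13 | 1-{3-[(2R)-5-hydroxy-5-methyl-2-(prop-1-en-2-yl)hexyl]-6-methoxy-2,4-bis[(trimethylsilyl)oxy]phenyl}-2-[(trimethylsilyl)oxy]ethan-1-one (tris(trimethylsilyl) ether of 19) | C=C(C)[C@H](CCC(C)(C)O)Cc1c(O[Si](C)(C)C)cc(OC)c(C(=O)CO[Si](C)(C)C)c1O[Si](C)(C)C
F5 | step 13 | 2-{2,4-bis[(tert-butyldimethylsilyl)oxy]phenyl}-9-[(2R)-5-hydroxy-5-methyl-2-(prop-1-en-2-yl)hexyl]-6-methoxy-8-[(trimethylsilyl)oxy]-2H-1,3-benzodioxepin-5(4H)-one (8-O-trimethylsilyl ether of 23) | C=C(C)[C@H](CCC(C)(C)O)Cc1c(O[Si](C)(C)C)cc(OC)c2C(=O)COC(c3ccc(O[Si](C)(C)C(C)(C)C)cc3O[Si](C)(C)C(C)(C)C)Oc12
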